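## Retrosynthetic overview

1. Numbering: ring A = C1–C5 and C10; ring B = C5–C10; C11 = OCH2 on C9; C12 = exocyclic CH2 on C8 (also used for the monocyclic ring-B intermediates, where C1–C2 is the acetate arm on C10 and C4–C3 the isobutyrate arm on C5). The plan rests on the C2(OAc)–C3(=O) pair of ring A: two adjacent carbons at the acyloin oxidation level, between C1H2 and quaternary C4, which can be joined reductively as two ester carbons.
2. Last disconnections: C11–OAr (Mitsunobu with isofraxidin) and C9–C11 (SE2′ reaction of a ring-B allylsilane C9=C8–CH2SiMe3 with formaldehyde, which also creates C8=C12).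
3. Key disconnection: C2–C3, silyl-trapped acyloin condensation of the ring-B diester; the 2-acetoxy-3-ketone is then released from the 2,3-bis(silyloxy)alkene by kinetic protonation at C2 and acetylation.
4. Ring-B substituents: allylsilane from the C9 ketone (C8 silylmethylation, enol triflate, reduction); quaternary C10 by reductive alkylation of a C10 exo-methylene ketone with methyl bromoacetate; C5–C4 by catalytic asymmetric Mukaiyama–Michael addition to cyclohexenone.
5. Ring order: ring B is bought as cyclohexenone, ring A is closed in step 7, the coumarin is attached last.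

Key step: step 7

Remark 1: the (S)-configured oxazaborolidinium catalyst is assumed to give the (S)-adduct 3; if the sense of induction is the opposite, its mirror image made from (R)-diphenylprolinol is used.
Remark 2: 2-methylcyclohex-2-en-1-one is not used as the acceptor because it lacks the α-hydrogen that organises binding to this catalyst; the C10 methyl is brought in by steps 2 and 3 instead.

## Route

Step 1
Reactants: 1 cyclohex-2-en-1-one; 2 1-methoxy-2-methyl-1-(trimethylsilyloxy)prop-1-ene
Product: 3 methyl 2-methyl-2-[(1S)-3-(trimethylsilyloxy)cyclohex-2-en-1-yl]propanoate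
Conditions: (S)-1-(2-methylphenyl)-3,3-diphenyltetrahydro-1H,3H-pyrrolo[1,2-c][1,3,2]oxazaborole protonated with HN(SO2CF3)2 (20 mol%), Ph3P=O (25 mol%), toluene, −20 °C; pentane, filtration, no aqueous work-up
Reagents that add atoms: none
Why: Catalytic enantioselective Mukaiyama–Michael addition, in which the chiral oxazaborolidinium ion binds the enone carbonyl and shields one face of the β-carbon, triphenylphosphine oxide intercepts silyl cations that would open a racemic pathway, and silyl transfer releases the adduct as the C9–C10 silyl enol ether, so the catalyst sets C5 (S) and the enol ether fixes where the next carbon enters.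

Step 2
Reactants: 3 methyl 2-methyl-2-[(1S)-3-(trimethylsilyloxy)cyclohex-2-en-1-yl]propanoate
Product: 6 methyl 2-methyl-2-[(1S)-2-methylidene-3-oxocyclohexyl]propanoate, via Mannich base 4 (not isolated), via methiodide 5 (not isolated)
Conditions: dimethyl(methylidene)ammonium iodide, CH2Cl2, 0 °C → rt; aq NaHCO3 work-up; MeI, Et2O, rt; aq NaHCO3/CH2Cl2, rt; used at once
Reagents that add atoms: dimethyl(methylidene)ammonium iodide, C=[N+](C)C.[I-]
Why: Mannich reaction of the silyl enol ether with the iminium salt places the one-carbon unit at C10 only, and N-methylation followed by mild base elimination (Hofmann-type) gives the exo-methylene ketone, bicarbonate being too weak to move the alkene into the ring, so C5 is untouched.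

Step 3
Reactants: 6 methyl 2-methyl-2-[(1S)-2-methylidene-3-oxocyclohexyl]propanoate; 7 methyl bromoacetate
Product: 9 methyl 2-[(1S,2R)-2-(2-methoxy-2-oxoethyl)-2-methyl-3-oxocyclohexyl]-2-methylpropanoate, via lithium enolate 8 (not isolated)
Conditions: LiBH(s-Bu)3 (1.05 equiv), THF, −78 °C; then 7, DMPU, −78 → 0 °C
Reagents that add atoms: none
Why: Reductive alkylation, in which the hindered borohydride adds hydride 1,4 to the unsubstituted methylene terminus and so gives the tetrasubstituted C9–C10 enolate regiospecifically while turning the methylene into the C10 methyl, and bromoacetate then alkylates C10 anti to the bulky C5 side chain (held pseudoaxial by allylic strain with the methyl), which sets the quaternary centre (R) with the two ester arms trans.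

Step 4
Reactants: 9 methyl 2-[(1S,2R)-2-(2-methoxy-2-oxoethyl)-2-methyl-3-oxocyclohexyl]-2-methylpropanoate
Product: 11 methyl 2-[(1S,2R)-2-(2-methoxy-2-oxoethyl)-2-methyl-3-oxo-4-[(trimethylsilyl)methyl]cyclohexyl]-2-methylpropanoate (C8 epimers), via lithium enolate 10 (not isolated)
Conditions: LiN(i-Pr)2 (1.05 equiv), THF, −78 °C; Me3SiCH2OSO2CF3, −78 → −20 °C
Reagents that add atoms: (trimethylsilyl)methyl trifluoromethanesulfonate, C[Si](C)(C)COS(=O)(=O)C(F)(F)F
Why: Kinetic enolate alkylation, in which the amide base can deprotonate the ketone only at C8 because C10 is quaternary (and faster than the one enolisable, hindered ester CH2), and the lithium enolate is C-alkylated by the very reactive silylmethyl triflate; the C8 configuration is of no consequence because C8 becomes trigonal in step 5.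

Step 5
Reactants: 11 methyl 2-[(1S,2R)-2-(2-methoxy-2-oxoethyl)-2-methyl-3-oxo-4-[(trimethylsilyl)methyl]cyclohexyl]-2-methylpropanoate
Product: 13 methyl 2-[(1S,2R)-2-(2-methoxy-2-oxoethyl)-2-methyl-3-(trifluoromethanesulfonyloxy)-4-[(trimethylsilyl)methyl]cyclohex-3-en-1-yl]-2-methylpropanoate, via potassium enolate 12 (not isolated)
Conditions: KN(SiMe3)2, THF, −78 °C; PhN(SO2CF3)2, −78 → 0 °C
Reagents that add atoms: N-phenylbis(trifluoromethanesulfonimide), O=S(=O)(N(c1ccccc1)S(=O)(=O)C(F)(F)F)C(F)(F)F
Why: Enol triflate formation, in which the only remaining α-hydrogen of the ketone (C8–H) is removed and the potassium enolate is sulfonylated on oxygen, giving the tetrasubstituted C8=C9 enol triflate as a single regioisomer.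

Step 6
Reactants: 13 methyl 2-[(1S,2R)-2-(2-methoxy-2-oxoethyl)-2-methyl-3-(trifluoromethanesulfonyloxy)-4-[(trimethylsilyl)methyl]cyclohex-3-en-1-yl]-2-methylpropanoate
Product: 14 methyl 2-[(1S,2S)-2-(2-methoxy-2-oxoethyl)-2-methyl-4-[(trimethylsilyl)methyl]cyclohex-3-en-1-yl]-2-methylpropanoate
Conditions: Pd(OAc)2 (5 mol%), PPh3 (10 mol%), HCO2H, n-Bu3N, DMF, 60 °C
Reagents that add atoms: none
Why: Palladium-catalysed formate reduction of the enol triflate (oxidative addition to zerovalent palladium, exchange of triflate for formate, loss of CO2, C–H reductive elimination) replaces OTf by H at C9 in an amine-buffered medium that leaves the allylsilane and both esters intact.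

Step 7
Reactants: 14 methyl 2-[(1S,2S)-2-(2-methoxy-2-oxoethyl)-2-methyl-4-[(trimethylsilyl)methyl]cyclohex-3-en-1-yl]-2-methylpropanoate
Product: 15 (5S,10S)-4,4,10-trimethyl-2,3-bis(trimethylsilyloxy)-8-[(trimethylsilyl)methyl]decalin-2(3),8(9)-diene
Conditions: Na dispersion (4.4 equiv), Me3SiCl (5 equiv), toluene, reflux, argon, slow addition of 14; filtration under argon, used crude
Reagents that add atoms: chlorotrimethylsilane, C[Si](C)(C)Cl
Why: Sodium transfers electrons to both ester carbonyls, the two ketyl radical anions couple C2 to C3, two methoxides leave to give the 2,3-dione, and two further electrons give the enediolate, which Me3SiCl traps as the bis(silyl) enediol ether while it also silylates methoxide and so shuts down Dieckmann and Claisen pathways. The closest known reaction type is the silyl-trapped acyloin cyclisation of 1,6-diesters to cyclohexene-1,2-diol bis(silyl) ethers, a standard six-ring closure that tolerates esters on quaternary carbon. Ring A closes as a six-membered carbocycle by intramolecular coupling of two arms that are held trans and equatorial on ring B, and the gem-dimethyl group at C4 favours the folded conformer. No stereocentre is formed, and C5 and C10 are not α to a carbonyl, so they are carried through unchanged. The step needs chemoselectivity, which is secured because neither the allylsilane nor the trisubstituted alkene accepts an electron from sodium in toluene, and it needs ring closure to beat intermolecular coupling, which slow addition of the diester secures.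

Step 8
Reactants: 15 (5S,10S)-4,4,10-trimethyl-2,3-bis(trimethylsilyloxy)-8-[(trimethylsilyl)methyl]decalin-2(3),8(9)-diene
Product: 17 (2R,5S,10S)-2-hydroxy-4,4,10-trimethyl-8-[(trimethylsilyl)methyl]decal-8(9)-en-3-one, via 2-silyloxy ketone 16 (not isolated)
Conditions: (±)-camphor-10-sulfonic acid (1.0 equiv), CH2Cl2, −78 °C; then MeOH, −78 → −20 °C; NaHCO3 quench
Reagents that add atoms: none
Why: Acid hydrolysis of a silyl enol ether goes through rate-limiting protonation on carbon, so the bulky sulfonic acid should reach the less hindered C2 (C3 is flanked by quaternary C4) from the face opposite the axial methyl groups on C10 and C4, the C3 oxocarbenium ion collapses to the ketone while C2 keeps its oxygen syn to the angular methyl (2R), and methanol then cleaves the remaining silyl ether at a temperature too low to enolise the ketol.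

Step 9
Reactants: 17 (2R,5S,10S)-2-hydroxy-4,4,10-trimethyl-8-[(trimethylsilyl)methyl]decal-8(9)-en-3-one
Product: 18 (2R,5S,10S)-2-acetoxy-4,4,10-trimethyl-8-[(trimethylsilyl)methyl]decal-8(9)-en-3-one
Conditions: Ac2O, pyridine, 4-(dimethylamino)pyridine (cat.), CH2Cl2, 0 °C
Reagents that add atoms: acetic anhydride, CC(=O)OC(C)=O
Why: Nucleophile-catalysed O-acylation of the secondary ketol at 0 °C under weakly basic conditions that do not enolise C3 towards C2, so the 2R configuration is carried into the acetate.

Step 10
Reactants: 18 (2R,5S,10S)-2-acetoxy-4,4,10-trimethyl-8-[(trimethylsilyl)methyl]decal-8(9)-en-3-one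
Product: 19 (2R,5S,9S,10R)-2-acetoxy-9-(hydroxymethyl)-4,4,10-trimethyl-8-methylidenedecalin-3-one
Conditions: (CH2O)n, Me2AlCl (2.5 equiv), CH2Cl2, −78 → −20 °C; cold dilute aq HCl work-up
Reagents that add atoms: paraformaldehyde (as formaldehyde), C=O
Why: Hosomi–Sakurai-type SE2′ hydroxymethylation, in which the formaldehyde–Me2AlCl complex bonds to C9 on the face opposite the axial C10 methyl (axial attack on the ring-B half-chair), the β-silyl cation at C8 loses silicon to give the exocyclic C8=C12 alkene, which sets C9 (S), and the methylaluminium reagent scavenges protons and holds the product as an aluminium alkoxide, which should suppress protodesilylation and a second Prins-type addition.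

Step 11
Reactants: 19 (2R,5S,9S,10R)-2-acetoxy-9-(hydroxymethyl)-4,4,10-trimethyl-8-methylidenedecalin-3-one; 20 isofraxidin (7-hydroxy-6,8-dimethoxycoumarin)
Product: 21 (2R,5S,9S,10R)-2-acetoxy-9-[(6,8-dimethoxy-2-oxo-2H-chromen-7-yl)oxymethyl]-4,4,10-trimethyl-8-methylidenedecalin-3-one (CNP0183157.1)
Conditions: PPh3, diisopropyl azodicarboxylate, THF, 0 °C → rt
Reagents that add atoms: none
Why: Mitsunobu etherification, in which the acidic 7-hydroxycoumarin protonates the betaine and its phenoxide displaces the oxyphosphonium group at primary C11 in an SN2 step that touches no stereocentre, under near-neutral conditions that leave the acetoxy ketone and the exocyclic alkene alone.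

## Compound list

1 | cyclohex-2-en-1-one | O=C1C=CCCC1 | starting material
2 | 1-methoxy-2-methyl-1-(trimethylsilyloxy)prop-1-ene | COC(O[Si](C)(C)C)=C(C)C | starting material
3 | methyl 2-methyl-2-[(1S)-3-(trimethylsilyloxy)cyclohex-2-en-1-yl]propanoate | COC(=O)C(C)(C)[C@H]1CCCC(O[Si](C)(C)C)=C1 | intermediate
4 | methyl 2-[(1S)-2-[(dimethylamino)methyl]-3-oxocyclohexyl]-2-methylpropanoate (Mannich base, C10 epimers) | COC(=O)C(C)(C)[C@H]1CCCC(=O)C1CN(C)C | intermediate
5 | {(6S)-6-(1-methoxy-2-methyl-1-oxopropan-2-yl)-2-oxocyclohexyl}methyl-trimethylammonium iodide (methiodide, C10 epimers) | COC(=O)C(C)(C)[C@H]1CCCC(=O)C1C[N+](C)(C)C.[I-] | intermediate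
6 | methyl 2-methyl-2-[(1S)-2-methylidene-3-oxocyclohexyl]propanoate | COC(=O)C(C)(C)[C@H]1CCCC(=O)C1=C | intermediate
7 | methyl bromoacetate | COC(=O)CBr | starting material
8 | lithium (3S)-3-(1-methoxy-2-methyl-1-oxopropan-2-yl)-2-methylcyclohex-1-en-1-olate | COC(=O)C(C)(C)[C@H]1CCCC([O-])=C1C.[Li+] | intermediate
9 | methyl 2-[(1S,2R)-2-(2-methoxy-2-oxoethyl)-2-methyl-3-oxocyclohexyl]-2-methylpropanoate | COC(=O)C[C@@]1(C)C(=O)CCC[C@@H]1C(C)(C)C(=O)OC | intermediate
10 | lithium C8–C9 enolate of 9 | COC(=O)C[C@@]1(C)C([O-])=CCC[C@@H]1C(C)(C)C(=O)OC.[Li+] | intermediate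
11 | methyl 2-[(1S,2R)-2-(2-methoxy-2-oxoethyl)-2-methyl-3-oxo-4-[(trimethylsilyl)methyl]cyclohexyl]-2-methylpropanoate (C8 epimers) | COC(=O)C[C@@]1(C)C(=O)C(C[Si](C)(C)C)CC[C@@H]1C(C)(C)C(=O)OC | intermediate
12 | potassium C8–C9 enolate of 11 | COC(=O)C[C@@]1(C)C([O-])=C(C[Si](C)(C)C)CC[C@@H]1C(C)(C)C(=O)OC.[K+] | intermediate
13 | methyl 2-[(1S,2R)-2-(2-methoxy-2-oxoethyl)-2-methyl-3-(trifluoromethanesulfonyloxy)-4-[(trimethylsilyl)methyl]cyclohex-3-en-1-yl]-2-methylpropanoate | COC(=O)C[C@@]1(C)C(OS(=O)(=O)C(F)(F)F)=C(C[Si](C)(C)C)CC[C@@H]1C(C)(C)C(=O)OC | intermediate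
14 | methyl 2-[(1S,2S)-2-(2-methoxy-2-oxoethyl)-2-methyl-4-[(trimethylsilyl)methyl]cyclohex-3-en-1-yl]-2-methylpropanoate (ring-B allylsilane diester) | COC(=O)C[C@@]1(C)C=C(C[Si](C)(C)C)CC[C@@H]1C(C)(C)C(=O)OC | intermediate
15 | (5S,10S)-4,4,10-trimethyl-2,3-bis(trimethylsilyloxy)-8-[(trimethylsilyl)methyl]decalin-2(3),8(9)-diene | C[Si](C)(C)OC1=C(O[Si](C)(C)C)C(C)(C)[C@H]2CCC(C[Si](C)(C)C)=C[C@]2(C)C1 | intermediate
16 | (2R,5S,10S)-4,4,10-trimethyl-2-(trimethylsilyloxy)-8-[(trimethylsilyl)methyl]decal-8(9)-en-3-one | C[Si](C)(C)CC1=C[C@]2(C)C[C@@H](O[Si](C)(C)C)C(=O)C(C)(C)[C@H]2CC1 | intermediate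
17 | (2R,5S,10S)-2-hydroxy-4,4,10-trimethyl-8-[(trimethylsilyl)methyl]decal-8(9)-en-3-one | C[Si](C)(C)CC1=C[C@]2(C)C[C@@H](O)C(=O)C(C)(C)[C@H]2CC1 | intermediate
18 | (2R,5S,10S)-2-acetoxy-4,4,10-trimethyl-8-[(trimethylsilyl)methyl]decal-8(9)-en-3-one | C[Si](C)(C)CC1=C[C@]2(C)C[C@@H](OC(C)=O)C(=O)C(C)(C)[C@H]2CC1 | intermediate
19 | (2R,5S,9S,10R)-2-acetoxy-9-(hydroxymethyl)-4,4,10-trimethyl-8-methylidenedecalin-3-one | C=C1CC[C@@H]2C(C)(C)C(=O)[C@H](OC(C)=O)C[C@@]2(C)[C@H]1CO | intermediate
20 | isofraxidin (7-hydroxy-6,8-dimethoxycoumarin) | COc1cc2ccc(=O)oc2c(OC)c1O | starting material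
21 | (2R,5S,9S,10R)-2-acetoxy-9-[(6,8-dimethoxy-2-oxo-2H-chromen-7-yl)oxymethyl]-4,4,10-trimethyl-8-methylidenedecalin-3-one | C=C1CC[C@@H]2C(C)(C)C(=O)[C@H](OC(C)=O)C[C@@]2(C)[C@H]1COc1c(OC)cc2ccc(=O)oc2c1OC | target

## Step count and risks

Total step count: 11. Longest linear sequence: 11 steps (1 and 2 to 21).

**Step 8 (release of the ketol).** What may go wrong: proton delivery to C3 instead of C2, proton delivery to C2 from the methyl-bearing face, or equilibration of the ketol through its enediol; each scrambles the position or the configuration of the C2 oxygen. The fallback sets out from 15 and comes back at 18. Unselective hydrolysis of 15 (1 M HCl, THF, 0 °C) gives the mixed ring-A ketols, represented by the 3-hydroxy-2-ketone F1. Dess–Martin periodinane oxidises the mixture to the 2,3-dione, which can enolise only towards C1 because C4 is quaternary, and it is obtained as the diosphenol, the 2-hydroxy-1-en-3-one F2, so the question of site disappears. Ac2O in pyridine gives the diosphenol acetate, the 2-acetoxy-1-en-3-one F3. Hydrogenation (H2, Pd/C, EtOAc, stopped after one equivalent) should reduce the conjugated C1=C2 bond before the hindered allylsilane alkene and add hydrogen from the face opposite the angular methyl, which places the acetate syn to that methyl and returns to 18.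

**Step 7 (acyloin ring closure).** What may go wrong: intermolecular coupling and oligomerisation, incomplete electron transfer to the hindered ester on quaternary C4, or loss of the allylic silicon on hot sodium. The fallback forms the same C2–C3 bond by a pinacol coupling at the aldehyde oxidation level; it sets out from 14 and comes back at 18. LiAlH4 (THF, 0 °C) reduces both esters to the diol F4, and Swern oxidation gives the dialdehyde F5. SmI2 (THF, t-BuOH) closes ring A by pinacol coupling to the 2,3-diol F6, whose diol configuration is of no consequence. Double oxidation with DMSO, (CF3CO)2O and Et3N gives the diosphenol F2, which is taken through the acetate F3 and hydrogenation to 18 as described for step 8.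

**Step 10 (hydroxymethylation at C9).** What may go wrong: protodesilylation of the allylsilane without C–C bond formation, slow attack at C9 next to quaternary C10, or a second Prins-type addition of formaldehyde to the new exocyclic alkene; the SN2 displacement of step 11 at β-branched C11 by a doubly ortho-substituted phenol is a related weak point. The fallback brings in C11 already bound to the coumarin oxygen; it sets out from 18 (and from 20 for the electrophile) and comes back at 21, bypassing 19. Isofraxidin 20 is O-alkylated with chloromethyl methyl sulfide (NaH, NaI, DMF) to the methylthiomethyl ether F7, and SO2Cl2 (CH2Cl2, 0 °C) converts this to the chloromethyl ether F8. SnCl4 (tin tetrachloride, CH2Cl2, −78 °C) ionises F8 to the aryloxymethyl cation, which the allylsilane 18 should capture at C9 on the face opposite the angular methyl with loss of silicon, giving 21 directly; the product is an ether and cannot undergo a further Prins reaction.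

## Further compounds

F1 | step 8 | 3-hydroxy-4,4,10-trimethyl-8-[(trimethylsilyl)methyl]decal-8(9)-en-2-one (C5 and C10 as in 15; mixed with 17 and its C2 epimer) | C[Si](C)(C)CC1=C[C@]2(C)CC(=O)C(O)C(C)(C)[C@H]2CC1
F2 | step 8 | 2-hydroxy-4,4,10-trimethyl-8-[(trimethylsilyl)methyl]decalin-1,8(9)-dien-3-one (diosphenol, C5 and C10 as in 15) | C[Si](C)(C)CC1=C[C@]2(C)C=C(O)C(=O)C(C)(C)[C@H]2CC1
F3 | step 8 | 2-acetoxy-4,4,10-trimethyl-8-[(trimethylsilyl)methyl]decalin-1,8(9)-dien-3-one (diosphenol acetate, C5 and C10 as in 15) | C[Si](C)(C)CC1=C[C@]2(C)C=C(OC(C)=O)C(=O)C(C)(C)[C@H]2CC1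
F4 | step 7 | 2-[(1S,2S)-2-(2-hydroxyethyl)-2-methyl-4-[(trimethylsilyl)methyl]cyclohex-3-en-1-yl]-2-methylpropan-1-ol | OCC[C@@]1(C)C=C(C[Si](C)(C)C)CC[C@@H]1C(C)(C)CO
F5 | step 7 | 2-methyl-2-[(1S,2S)-2-methyl-2-(2-oxoethyl)-4-[(trimethylsilyl)methyl]cyclohex-3-en-1-yl]propanal | O=CC[C@@]1(C)C=C(C[Si](C)(C)C)CC[C@@H]1C(C)(C)C=O
F6 | step 7 | 4,4,10-trimethyl-8-[(trimethylsilyl)methyl]decal-8(9)-ene-2,3-diol (C5 and C10 as in 15, diol epimers) | C[Si](C)(C)CC1=C[C@]2(C)CC(O)C(O)C(C)(C)[C@H]2CC1
F7 | step 10 | 6,8-dimethoxy-7-[(methylsulfanyl)methoxy]coumarin | COc1cc2ccc(=O)oc2c(OC)c1OCSC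
F8 | step 10 | 7-(chloromethoxy)-6,8-dimethoxycoumarin | COc1cc2ccc(=O)oc2c(OC)c1OCCl
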